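**Retrosynthetic overview**

1. The 11-membered ring is closed last, by a Nozaki–Hiyama–Kishi coupling between the carbon that bears the exocyclic methylene and the acetoxy-bearing carbon. Its six-carbon bridge, with the methyl stereocentre, is C1–C6 of (S)-β-citronellene, attached to the cyclohexene ring by B-alkyl Suzuki–Miyaura coupling.
2. The cyclopentane is made in one operation: a radical [3+2] annulation lays ethylene across the side-chain carbon and the methyl-bearing enone carbon of a 4-(bromoacetate)-substituted 3-methylcyclohex-2-enone, giving the cis-hydrindanone with its angular methyl.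
3. Enabling feature: the two unsubstituted CH2 groups of the cyclopentane lie between (a) the ring CH that carries the C(=CH2) carbon and (b) the angular quaternary carbon, which is β to the cyclohexene carbon bearing the allylic OH. With the C(=CH2) carbon at the ester level and that carbinol carbon as a ketone, (a) is an electrophilic α-ester radical site and (b) a radicophilic enone β-carbon, so an ethylene unit fits between them with alternating polarity.
4. The single ring ketone then directs the rest of the six-membered-ring work: dehydrogenation, α-iodination and coupling on one side; α′-hydroxylation and hydroxyl-directed reduction (trans-diol) on the other.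
5. Ring order: cyclohexane (asymmetric conjugate addition to cyclohexenone; its methyl stereocentre relays to the ring-fusion CH and is erased in step 7) → cyclopentane (key step) → 11-membered ring.

Key step: step 6

Remark on the chemistry: the ester-bearing cyclopentane carbon formed in step 6 is expected mainly in the exo (convex-face) configuration, so compounds 12 to 21 are drawn as that epimer; the route does not depend on this, because step 13 resets the centre.

**Route**

Step 1
Reactants: 1 cyclohex-2-en-1-one; 2 methyl iodoacetate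
Product: 4 methyl 2-[(1S,2R)-2-methyl-6-oxocyclohexyl]acetate, via methylzinc enolate 3 (not isolated)
Conditions: Me2Zn, Cu(OTf)2 (2 mol%), binaphthol-derived bis(1-phenylethyl)amine phosphoramidite ligand (4 mol%; the enantiomer that gives the R methyl centre), toluene, −30 °C; then 2, HMPA, −30 to 0 °C
Reagents that add atoms: dimethylzinc, C[Zn]C
Why: Copper-catalysed asymmetric conjugate addition sets the methyl stereocentre under ligand control, and the regiodefined zinc enolate is alkylated by the iodoacetate anti to that methyl, the trans arrangement also being the thermodynamically preferred one at this epimerizable α-carbon.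

Step 2
Reactants: 4 methyl 2-[(1S,2R)-2-methyl-6-oxocyclohexyl]acetate
Product: 6 methyl 2-[(1S,6R)-6-methyl-2-(trifluoromethylsulfonyloxy)cyclohex-2-en-1-yl]acetate, via lithium enolate 5 (not isolated)
Conditions: LiN(iPr)2, THF, −78 °C; then PhNTf2, −78 to 0 °C
Reagents that add atoms: N-phenylbis(trifluoromethanesulfonimide), O=S(=O)(N(c1ccccc1)S(=O)(=O)C(F)(F)F)C(F)(F)F
Why: Kinetic deprotonation of the ketone (more acidic than the ester) at its unhindered CH2 rather than at the substituted α-methine gives the less substituted enolate, which is O-sulfonylated (enol triflate formation) without touching either stereocentre.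

Step 3
Reactants: 6 methyl 2-[(1S,6R)-6-methyl-2-(trifluoromethylsulfonyloxy)cyclohex-2-en-1-yl]acetate
Product: 7 methyl 2-[(1S,6R)-2,6-dimethylcyclohex-2-en-1-yl]acetate
Conditions: MeMgBr, Fe(acac)3 (5 mol%), THF/NMP, −30 °C
Reagents that add atoms: methylmagnesium bromide, C[Mg]Br
Why: Iron-catalysed Kumada-type cross-coupling of an alkenyl triflate is fast enough at low temperature to spare the methyl ester and installs the future angular methyl on the ring alkene.

Step 4
Reactants: 7 methyl 2-[(1S,6R)-2,6-dimethylcyclohex-2-en-1-yl]acetate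
Product: 9 methyl 2-bromo-2-[(1S,6R)-2,6-dimethylcyclohex-2-en-1-yl]acetate (both CHBr epimers), via lithium ester enolate 8 (not isolated)
Conditions: LiN(iPr)2, THF, −78 °C; then BrCCl2CCl2Br, −78 °C
Reagents that add atoms: 1,2-dibromotetrachloroethane, BrC(Cl)(Cl)C(Cl)(Cl)Br
Why: The ester α-carbon is now the only acidic position, so enolate bromination gives the α-bromo ester, whose configuration is irrelevant because this carbon becomes a radical in step 6.

Step 5
Reactants: 9 methyl 2-bromo-2-[(1S,6R)-2,6-dimethylcyclohex-2-en-1-yl]acetate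
Product: 10 methyl 2-bromo-2-[(1S,6R)-2,6-dimethyl-4-oxocyclohex-2-en-1-yl]acetate (both CHBr epimers)
Conditions: CrO3, 3,5-dimethylpyrazole, CH2Cl2, −20 °C
Reagents that add atoms: chromium trioxide, O=[Cr](=O)=O
Why: Allylic oxidation with the CrO3–dimethylpyrazole complex converts the ring CH2 next to the unsubstituted alkene carbon into the enone carbonyl, the only other ring allylic position being a hindered methine that cannot become a ketone, and the non-basic medium avoids loss of HBr from the product.

Step 6
Reactants: 10 methyl 2-bromo-2-[(1S,6R)-2,6-dimethyl-4-oxocyclohex-2-en-1-yl]acetate; 11 ethylene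
Product: 12 methyl (1S,3aR,7R,7aR)-3a,7-dimethyl-5-oxooctahydro-1H-indene-1-carboxylate
Conditions: ethylene (20 bar), (Me3Si)3SiH (slow addition), AIBN (cat.), benzene, 80 °C
Reagents that add atoms: none
Why: Bromine abstraction by the silyl radical gives an electrophilic α-ester radical that adds to ethylene (first new C–C bond), and the resulting nucleophilic primary radical closes onto the methyl-bearing β-carbon of the enone (second new C–C bond) before the α-keto radical takes hydrogen from the silane. The closest known reaction type is the radical [3+2] annulation of but-3-enyl-type α-carbonyl radicals with alkenes (intermolecular addition, then a Giese-type cyclization onto an acceptor), here with ethylene as the alkene. The cyclopentane closes in the 5-exo-trig mode, which the polarization of the enone secures over 6-endo attack at the α-carbon. The angular quaternary centre is controlled by the ring stereocentre that carries the side chain, since the three-atom tether reaches only the adjacent enone face and therefore gives the cis ring fusion; the ester-bearing centre is set in the intermolecular addition without reliable control and is corrected in step 13. The step needs addition to ethylene to outrun reduction of the first radical, and ring closure to outrun a second ethylene insertion, which the ethylene pressure, the slow silane addition and the fast cyclization onto an enone provide.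

Step 7
Reactants: 12 methyl (1S,3aR,7R,7aR)-3a,7-dimethyl-5-oxooctahydro-1H-indene-1-carboxylate
Product: 13 methyl (1S,3aR,7aR)-3a,7-dimethyl-5-oxo-2,3,3a,4,5,7a-hexahydro-1H-indene-1-carboxylate
Conditions: IBX, DMSO, 70 °C
Reagents that add atoms: none
Why: IBX dehydrogenation of the cyclohexanone can proceed only toward the methyl-bearing carbon, because the other α-carbon adjoins the quaternary centre, so it gives the β-methyl enone and removes the relay stereocentre.

Step 8
Reactants: 13 methyl (1S,3aR,7aR)-3a,7-dimethyl-5-oxo-2,3,3a,4,5,7a-hexahydro-1H-indene-1-carboxylate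
Product: 14 methyl (1S,3aR,7aR)-6-iodo-3a,7-dimethyl-5-oxo-2,3,3a,4,5,7a-hexahydro-1H-indene-1-carboxylate
Conditions: I2, pyridine, CH2Cl2, rt
Reagents that add atoms: iodine, II
Why: α-Iodination of an enone with iodine/pyridine proceeds by conjugate addition of pyridine, iodination of the enolate and elimination, and gives the 2-iodoenone needed for cross-coupling.

Step 9
Reactants: 14 methyl (1S,3aR,7aR)-6-iodo-3a,7-dimethyl-5-oxo-2,3,3a,4,5,7a-hexahydro-1H-indene-1-carboxylate; 15 (S)-β-citronellene [(S)-3,7-dimethylocta-1,6-diene]
Product: 17 methyl (1S,3aR,7aR)-6-[(3S)-3,7-dimethyloct-6-en-1-yl]-3a,7-dimethyl-5-oxo-2,3,3a,4,5,7a-hexahydro-1H-indene-1-carboxylate, via B-alkyl-9-borabicyclononane 16 (not isolated)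
Conditions: 15, 9-BBN, THF, rt; then 14, PdCl2(dppf) (5 mol%), AsPh3, Cs2CO3, DMF/THF/H2O, rt
Reagents that add atoms: none
Why: 9-BBN hydroborates only the monosubstituted alkene of 15, and B-alkyl Suzuki–Miyaura coupling of the borane with the α-iodoenone forms the tetrasubstituted enone while carrying the chain stereocentre over unchanged.

Step 10
Reactants: 17 methyl (1S,3aR,7aR)-6-[(3S)-3,7-dimethyloct-6-en-1-yl]-3a,7-dimethyl-5-oxo-2,3,3a,4,5,7a-hexahydro-1H-indene-1-carboxylate
Product: 19 α′-hydroxy enone (4-hydroxy derivative of 17; hydroxyl cis to the angular methyl), via lithium dienolate 18 (not isolated)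
Conditions: LiN(iPr)2, THF, −78 °C; then 2-(phenylsulfonyl)-3-phenyloxaziridine, −78 °C
Reagents that add atoms: 2-(phenylsulfonyl)-3-phenyloxaziridine, O=S(=O)(N1OC1c1ccccc1)c1ccccc1
Why: Kinetic α′-deprotonation and oxygen transfer from the N-sulfonyloxaziridine (enolate hydroxylation) should occur on the convex face, opposite the cyclopentane carbon that is syn-axial to the reacting carbon, which gives the hydroxyl cis to the angular methyl; this is also the pseudo-equatorial, thermodynamically preferred ketol.

Step 11
Reactants: 19 α′-hydroxy enone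
Product: 20 trans-4,5-diol (new allylic hydroxyl trans to the first one; on the face of the cyclopentane ring)
Conditions: Me4NBH(OAc)3, MeCN/AcOH, −20 °C
Reagents that add atoms: none
Why: In the Saksena–Evans reduction the acetoxyborohydride binds the α′-hydroxyl and delivers hydride to the enone carbonyl from that same face (1,2-reduction), so the new allylic hydroxyl ends up trans to the first.

Step 12
Reactants: 20 trans-4,5-diol
Product: 21 4,5-bis(triethylsilyl) ether of 20
Conditions: Et3SiOTf, 2,6-lutidine, CH2Cl2, −78 to 0 °C
Reagents that add atoms: triethylsilyl trifluoromethanesulfonate, CC[Si](CC)(CC)OS(=O)(=O)C(F)(F)F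
Why: Silyl triflate with lutidine silylates even the hindered hydroxyl next to the quaternary carbon and protects both hydroxyls through the base and organometallic steps that follow.

Step 13
Reactants: 21 4,5-bis(triethylsilyl) ether
Product: 23 C1 epimer of 21 (ester on the concave face; cis to the cyclohexene ring), via lithium ester enolate 22 (not isolated)
Conditions: LiN(iPr)2, THF, −78 to −30 °C; then 2,6-di-tert-butyl-4-methylphenol, −78 °C
Reagents that add atoms: none
Why: Kinetic protonation of the exocyclic ester enolate by a bulky phenol from the less hindered convex face of the cis-hydrindane (the face of the angular methyl and ring-fusion hydrogen, away from the silyloxy-substituted six-membered ring) places the ester on the concave face, which is the configuration of the target whatever epimer ratio enters the step.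

Step 14
Reactants: 23 concave-face ester
Product: 25 methyl ketone (1-acetyl analogue of 23), via N-methoxy-N-methylamide 24 (not isolated)
Conditions: MeNH(OMe)·HCl, iPrMgCl, THF, −20 to 0 °C; then MeMgBr, 0 °C
Reagents that add atoms: N,O-dimethylhydroxylamine hydrochloride (atoms kept only in 24), CNOC.Cl; methylmagnesium bromide, C[Mg]Br
Why: The chloromagnesium amide converts the ester into the N-methoxy-N-methylamide, whose chelated tetrahedral adduct with MeMgBr survives until work-up and so gives the methyl ketone without over-addition and without enolizing the adjacent stereocentre.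

Step 15
Reactants: 25 methyl ketone
Product: 27 alkenyl triflate (1-[1-(trifluoromethylsulfonyloxy)vinyl] analogue of 25), via potassium enolate 26 (not isolated)
Conditions: KN(SiMe3)2, THF, −78 °C (ketone added to the base); then PhNTf2, −78 to 0 °C
Reagents that add atoms: N-phenylbis(trifluoromethanesulfonimide), O=S(=O)(N(c1ccccc1)S(=O)(=O)C(F)(F)F)C(F)(F)F
Why: Kinetic deprotonation of the methyl ketone at the methyl group rather than at the hindered ring methine, followed by O-sulfonylation, gives the 1,1-disubstituted enol triflate and leaves the adjacent stereocentre intact.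

Step 16
Reactants: 27 alkenyl triflate
Product: 29 aldehyde (side chain shortened to 3-methyl-6-oxohexyl), via vicinal diol 28 (not isolated)
Conditions: OsO4 (2 mol%), NaIO4, 2,6-lutidine, dioxane/H2O, rt
Reagents that add atoms: sodium periodate (oxygen donor through the osmium catalyst), [Na+].[O-]I(=O)(=O)=O
Why: In the Lemieux–Johnson oxidation OsO4 dihydroxylates the unhindered, electron-rich isopropylidene alkene in preference to the hindered tetrasubstituted ring alkene and the electron-poor enol triflate, and periodate cleaves the diol to the aldehyde.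

Step 17
Reactants: 29 aldehyde
Product: 30 macrocyclic allylic alcohol (both carbinol epimers; bis(triethylsilyl) ether)
Conditions: CrCl2, NiCl2 (cat.), DMSO/THF, rt, high dilution (slow addition of 29)
Reagents that add atoms: none
Why: In the Nozaki–Hiyama–Kishi reaction nickel inserts into the alkenyl triflate, the alkenyl group passes to chromium and adds chemoselectively to the aldehyde, which closes the 11-membered ring and creates the 2-methylene-1-ol unit directly; the carbinol configuration is not relied upon because steps 18 and 19 reset it.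

Step 18
Reactants: 30 macrocyclic allylic alcohol
Product: 31 macrocyclic α-methylene ketone (bis(triethylsilyl) ether)
Conditions: Dess–Martin periodinane, pyridine, CH2Cl2, 0 °C to rt
Reagents that add atoms: none
Why: Dess–Martin oxidation converts both carbinol epimers into one enone under buffered conditions that spare the silyl ethers and do not isomerize the exocyclic alkene.

Step 19
Reactants: 31 macrocyclic α-methylene ketone
Product: 32 macrocyclic (S)-allylic alcohol (bis(triethylsilyl) ether)
Conditions: (R)-2-methyl-CBS-oxazaborolidine, BH3·SMe2, THF, −30 °C; MeOH quench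
Reagents that add atoms: none
Why: Corey–Bakshi–Shibata reduction distinguishes the branched alkenyl group (large) from the ring CH2 (small), so the (R)-catalyst should deliver hydride in a 1,2 sense to give the S carbinol by reagent control.

Step 20
Reactants: 32 macrocyclic (S)-allylic alcohol
Product: 33 allylic acetate (bis(triethylsilyl) ether)
Conditions: Ac2O, pyridine, DMAP (cat.), CH2Cl2, rt
Reagents that add atoms: acetic anhydride, CC(=O)OC(C)=O
Why: DMAP-catalysed acylation esterifies the only free hydroxyl with retention at the carbinol carbon.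

Step 21
Reactants: 33 allylic acetate
Product: 34 target compound
Conditions: HF·pyridine, pyridine, THF, 0 °C to rt
Reagents that add atoms: none
Why: Buffered fluoride cleavage of the two triethylsilyl ethers leaves the allylic acetate and both alkenes untouched and releases the trans-diol.

**Compound list**

1 | cyclohex-2-en-1-one | O=C1C=CCCC1 | starting material
2 | methyl iodoacetate | COC(=O)CI | starting material
3 | methylzinc enolate of (R)-3-methylcyclohexanone (enolate toward C2) | C[Zn]OC1=C[C@H](C)CCC1 | intermediate
4 | methyl 2-[(1S,2R)-2-methyl-6-oxocyclohexyl]acetate (trans) | COC(=O)C[C@H]1[C@H](C)CCCC1=O | intermediate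
5 | lithium enolate of 4 (toward the ring CH2) | COC(=O)C[C@H]1[C@H](C)CCC=C1O[Li] | intermediate
6 | methyl 2-[(1S,6R)-6-methyl-2-(trifluoromethylsulfonyloxy)cyclohex-2-en-1-yl]acetate | COC(=O)C[C@H]1[C@H](C)CCC=C1OS(=O)(=O)C(F)(F)F | intermediate
7 | methyl 2-[(1S,6R)-2,6-dimethylcyclohex-2-en-1-yl]acetate | COC(=O)C[C@H]1[C@H](C)CCC=C1C | intermediate
8 | lithium ester enolate of 7 | COC(O[Li])=C[C@H]1[C@H](C)CCC=C1C | intermediate
9 | methyl 2-bromo-2-[(1S,6R)-2,6-dimethylcyclohex-2-en-1-yl]acetate (both CHBr epimers) | COC(=O)C(Br)[C@H]1[C@H](C)CCC=C1C | intermediate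
10 | methyl 2-bromo-2-[(1S,6R)-2,6-dimethyl-4-oxocyclohex-2-en-1-yl]acetate (both CHBr epimers) | COC(=O)C(Br)[C@H]1[C@H](C)CC(=O)C=C1C | intermediate
11 | ethylene | C=C | starting material
12 | methyl (1S,3aR,7R,7aR)-3a,7-dimethyl-5-oxooctahydro-1H-indene-1-carboxylate (cis-fused; ester on the convex face) | O=C1C[C@@]2(C)CC[C@H](C(=O)OC)[C@H]2[C@H](C)C1 | intermediate
13 | methyl (1S,3aR,7aR)-3a,7-dimethyl-5-oxo-2,3,3a,4,5,7a-hexahydro-1H-indene-1-carboxylate | O=C1C[C@@]2(C)CC[C@H](C(=O)OC)[C@H]2C(C)=C1 | intermediate
14 | methyl (1S,3aR,7aR)-6-iodo-3a,7-dimethyl-5-oxo-2,3,3a,4,5,7a-hexahydro-1H-indene-1-carboxylate | O=C1C[C@@]2(C)CC[C@H](C(=O)OC)[C@H]2C(C)=C1I | intermediate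
15 | (S)-β-citronellene, (S)-3,7-dimethylocta-1,6-diene | CC(C)=CCC[C@H](C)C=C | starting material
16 | B-(3,7-dimethyloct-6-en-1-yl)-9-borabicyclo[3.3.1]nonane (from 15; methyl centre unchanged) | CC(C)=CCC[C@H](C)CCB1C2CCCC1CCC2 | intermediate
17 | methyl (1S,3aR,7aR)-6-[(3S)-3,7-dimethyloct-6-en-1-yl]-3a,7-dimethyl-5-oxo-2,3,3a,4,5,7a-hexahydro-1H-indene-1-carboxylate | CC(C)=CCC[C@H](C)CCC1=C(C)[C@@H]2[C@@H](C(=O)OC)CC[C@]2(C)CC1=O | intermediate
18 | lithium cross-conjugated dienolate of 17 | CC(C)=CCC[C@H](C)CCC1=C(C)[C@@H]2[C@@H](C(=O)OC)CC[C@]2(C)C=C1O[Li] | intermediate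
19 | α′-hydroxy enone: 4-hydroxy derivative of 17, hydroxyl cis to the angular methyl | CC(C)=CCC[C@H](C)CCC1=C(C)[C@@H]2[C@@H](C(=O)OC)CC[C@]2(C)[C@@H](O)C1=O | intermediate
20 | trans-4,5-diol from 19 (5-hydroxyl on the face of the cyclopentane ring) | CC(C)=CCC[C@H](C)CCC1=C(C)[C@@H]2[C@@H](C(=O)OC)CC[C@]2(C)[C@@H](O)[C@@H]1O | intermediate
21 | 4,5-bis(triethylsilyl) ether of 20 | CC(C)=CCC[C@H](C)CCC1=C(C)[C@@H]2[C@@H](C(=O)OC)CC[C@]2(C)[C@@H](O[Si](CC)(CC)CC)[C@@H]1O[Si](CC)(CC)CC | intermediate
22 | lithium ester enolate of 21 | CC(C)=CCC[C@H](C)CCC1=C(C)[C@@H]2C(=C(OC)O[Li])CC[C@]2(C)[C@@H](O[Si](CC)(CC)CC)[C@@H]1O[Si](CC)(CC)CC | intermediate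
23 | C1 epimer of 21 (ester on the concave face, cis to the cyclohexene ring) | CC(C)=CCC[C@H](C)CCC1=C(C)[C@@H]2[C@H](C(=O)OC)CC[C@]2(C)[C@@H](O[Si](CC)(CC)CC)[C@@H]1O[Si](CC)(CC)CC | intermediate
24 | N-methoxy-N-methylamide corresponding to 23 | CC(C)=CCC[C@H](C)CCC1=C(C)[C@@H]2[C@H](C(=O)N(C)OC)CC[C@]2(C)[C@@H](O[Si](CC)(CC)CC)[C@@H]1O[Si](CC)(CC)CC | intermediate
25 | methyl ketone (1-acetyl analogue of 23) | CC(C)=CCC[C@H](C)CCC1=C(C)[C@@H]2[C@H](C(C)=O)CC[C@]2(C)[C@@H](O[Si](CC)(CC)CC)[C@@H]1O[Si](CC)(CC)CC | intermediate
26 | potassium enolate of 25 (toward the methyl group) | CC(C)=CCC[C@H](C)CCC1=C(C)[C@@H]2[C@H](C(=C)O[K])CC[C@]2(C)[C@@H](O[Si](CC)(CC)CC)[C@@H]1O[Si](CC)(CC)CC | intermediate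
27 | alkenyl triflate from 25 (1-(trifluoromethylsulfonyloxy)vinyl group on the cyclopentane) | CC(C)=CCC[C@H](C)CCC1=C(C)[C@@H]2[C@H](C(=C)OS(=O)(=O)C(F)(F)F)CC[C@]2(C)[C@@H](O[Si](CC)(CC)CC)[C@@H]1O[Si](CC)(CC)CC | intermediate
28 | vicinal diol from the isopropylidene alkene of 27 | CC(C)(O)C(O)CC[C@H](C)CCC1=C(C)[C@@H]2[C@H](C(=C)OS(=O)(=O)C(F)(F)F)CC[C@]2(C)[C@@H](O[Si](CC)(CC)CC)[C@@H]1O[Si](CC)(CC)CC | intermediate
29 | aldehyde (3-methyl-6-oxohexyl side chain) with alkenyl triflate | O=CCC[C@H](C)CCC1=C(C)[C@@H]2[C@H](C(=C)OS(=O)(=O)C(F)(F)F)CC[C@]2(C)[C@@H](O[Si](CC)(CC)CC)[C@@H]1O[Si](CC)(CC)CC | intermediate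
30 | macrocyclic allylic alcohol, bis(triethylsilyl) ether (both carbinol epimers) | C=C1C(O)CC[C@H](C)CCC2=C(C)[C@@H]3[C@H]1CC[C@]3(C)[C@@H](O[Si](CC)(CC)CC)[C@@H]2O[Si](CC)(CC)CC | intermediate
31 | macrocyclic α-methylene ketone, bis(triethylsilyl) ether | C=C1C(=O)CC[C@H](C)CCC2=C(C)[C@@H]3[C@H]1CC[C@]3(C)[C@@H](O[Si](CC)(CC)CC)[C@@H]2O[Si](CC)(CC)CC | intermediate
32 | macrocyclic (S)-allylic alcohol, bis(triethylsilyl) ether | C=C1[C@@H](O)CC[C@H](C)CCC2=C(C)[C@@H]3[C@H]1CC[C@]3(C)[C@@H](O[Si](CC)(CC)CC)[C@@H]2O[Si](CC)(CC)CC | intermediate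
33 | allylic acetate, bis(triethylsilyl) ether | C=C1[C@@H](OC(C)=O)CC[C@H](C)CCC2=C(C)[C@@H]3[C@H]1CC[C@]3(C)[C@@H](O[Si](CC)(CC)CC)[C@@H]2O[Si](CC)(CC)CC | intermediate
34 | CNP0192310.1 | C=C1[C@@H](OC(C)=O)CC[C@H](C)CCC2=C(C)[C@@H]3[C@H]1CC[C@]3(C)[C@@H](O)[C@@H]2O | target

Total step count: 21
Longest linear sequence: 21 steps (1 to 34; compounds 2, 11 and 15 are purchased and enter directly)

**Steps most likely to fail**

Step 6: reduction of the first radical by the silane, or a second ethylene insertion by the primary radical, may outrun the desired addition and ring closure. The fallback makes the two bonds in separate operations by known chemistry. It sets out from 7, whose lithium enolate 8 is alkylated with 2-bromoethyl trifluoromethanesulfonate to give methyl 4-bromo-2-(2,6-dimethylcyclohex-2-en-1-yl)butanoate F1 (ring configuration as in 7). Allylic oxidation with CrO3 and 3,5-dimethylpyrazole gives the enone, methyl 4-bromo-2-(2,6-dimethyl-4-oxocyclohex-2-en-1-yl)butanoate F2. Bu3SnH/AIBN in benzene at 80 °C then closes the cyclopentane by 5-exo-trig attack of the primary radical on the enone, and the route is rejoined at 12.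

Step 13: deprotonation of the hindered C–H may be incomplete, or proton transfer may not distinguish the two faces of the enolate well enough. The fallback sets the centre by hydrogen-atom transfer instead of proton transfer. It sets out from 21, whose enolate 22 is brominated with BrCCl2CCl2Br to give the tertiary α-bromo ester F3. Reduction with (Me3Si)3SiH and Et3B/air in toluene at −78 °C passes through a planar α-ester radical that takes hydrogen from the bulky silane on the convex face, and the route is rejoined at 23.

Step 17: oligomerization or protodemetalation of the alkenyl–metal species may compete with closure of the 11-membered ring. The fallback closes the same ring by a nickel-catalysed reductive aldehyde–alkyne coupling. It sets out from 27, which loses triflate on treatment with LiN(iPr)2 to give the terminal alkyne F4. Lemieux–Johnson cleavage of the isopropylidene alkene, through the vicinal diol F5, gives the ynal F6. Ni(cod)2 with the bulky carbene ligand 1,3-bis(2,6-diisopropylphenyl)imidazol-2-ylidene and Et3SiH, at high dilution, should then join the aldehyde carbon to the internal alkyne carbon (exocyclic mode) and give the macrocyclic tris(triethylsilyl) ether F7. Methanolysis of the unhindered allylic silyl ether (PPTS, MeOH, −10 °C) rejoins the route at 30, after which steps 18 and 19 set the carbinol configuration as before.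

**Further compounds**

F1 | step 6 | methyl 4-bromo-2-(2,6-dimethylcyclohex-2-en-1-yl)butanoate (ring configuration as in 7) | COC(=O)C(CCBr)[C@H]1[C@H](C)CCC=C1C
F2 | step 6 | methyl 4-bromo-2-(2,6-dimethyl-4-oxocyclohex-2-en-1-yl)butanoate (ring configuration as in 10) | COC(=O)C(CCBr)[C@H]1[C@H](C)CC(=O)C=C1C
F3 | step 13 | tertiary α-bromo ester from 21 (bromine on the ester-bearing cyclopentane carbon) | CC(C)=CCC[C@H](C)CCC1=C(C)[C@@H]2C(Br)(C(=O)OC)CC[C@]2(C)[C@@H](O[Si](CC)(CC)CC)[C@@H]1O[Si](CC)(CC)CC
F4 | step 17 | terminal alkyne from 27 (ethynyl group on the cyclopentane) | CC(C)=CCC[C@H](C)CCC1=C(C)[C@@H]2[C@H](C#C)CC[C@]2(C)[C@@H](O[Si](CC)(CC)CC)[C@@H]1O[Si](CC)(CC)CC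
F5 | step 17 | vicinal diol from the isopropylidene alkene of the alkyne | CC(C)(O)C(O)CC[C@H](C)CCC1=C(C)[C@@H]2[C@H](C#C)CC[C@]2(C)[C@@H](O[Si](CC)(CC)CC)[C@@H]1O[Si](CC)(CC)CC
F6 | step 17 | ynal (ethynyl group and 3-methyl-6-oxohexyl chain) | O=CCC[C@H](C)CCC1=C(C)[C@@H]2[C@H](C#C)CC[C@]2(C)[C@@H](O[Si](CC)(CC)CC)[C@@H]1O[Si](CC)(CC)CC
F7 | step 17 | macrocyclic tris(triethylsilyl) ether (both carbinol epimers) | C=C1C(O[Si](CC)(CC)CC)CC[C@H](C)CCC2=C(C)[C@@H]3[C@H]1CC[C@]3(C)[C@@H](O[Si](CC)(CC)CC)[C@@H]2O[Si](CC)(CC)CC
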